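**Plan**
Labels: O1, C2 (aryl), C3 (CH2OH arm), C4 (aroyl) and C5 of the oxolane; C7 is the ketone carbon on C4.
Cuts: C7=O and the arm C–OH are traced back to a C4=C7 arylidene and a CH2–Bpin arm. Then the ring bond C3–C4, the C7–aryl (alkyne–aryl) bond, the O1–C5 ether bond and the C2–C3 (carbinol–vinyl) bond are cut, in that order.
Enabling feature: C3–C4 is the one ring bond linking the C2–C3 side of O1 (an allylic ether once C3 and its arm are a vinyl group) to the C5–C4 side (a propargylic ether once C4≡C7 carries the aryl ring). Removing it leaves a 1,6-enyne whose terminal alkene carbon ends the cyclisation on palladium and can be handed to boron.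
Forward: the chain is joined by Grignard addition, O-propargylation and Sonogashira coupling. The only ring formed, the oxolane, closes in the borylative cyclisation, and one hydroboration–peroxide step then turns both C–B bonds into C–OH.
Stereochemistry: C2 comes from a lipase kinetic resolution, C3 is relayed from C2 in the ring closure (2,3-trans), and C4 comes from base equilibration of the aryl ketone to the all-trans oxolane.

Key step: step 6

Assumption: the labels above are also used as locants in the oxolane names. Compounds 12–14 are drawn as the diastereomer expected from borane attack on the ring face opposite the C3 arm; C4 and C7 are provisional there and are reset or erased in step 9, so any other isomer converges on 16.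

Step 1
Reactants: 1 3-(benzyloxy)-4-methoxybenzaldehyde (O-benzylisovanillin); 2 vinylmagnesium bromide
Product: 3 rac-1-[3-(benzyloxy)-4-methoxyphenyl]prop-2-en-1-ol
Conditions: THF, −78 to 0 °C; aq NH4Cl
Reagents that add atoms: vinylmagnesium bromide (2), C=C[Mg]Br
Why: Grignard 1,2-addition to a non-enolisable aromatic aldehyde should be clean; the carbinol carbon (future C2) forms as a racemate and is resolved in step 2.

Step 2
Reactants: 3 rac-1-[3-(benzyloxy)-4-methoxyphenyl]prop-2-en-1-ol
Product: 4 (S)-1-[3-(benzyloxy)-4-methoxyphenyl]prop-2-en-1-ol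
Conditions: immobilised Candida antarctica lipase B, isopropenyl acetate, toluene, 40 °C, stopped just past half conversion; chromatography
Reagents that add atoms: none
Why: Lipase-catalysed kinetic resolution by transesterification; under the empirical size rule for secondary alcohols (aryl large, vinyl medium) the R alcohol is acylated much faster, so the S alcohol that becomes C2 should remain and is separated from the acetate under neutral conditions that spare the acid-sensitive benzylic allylic alcohol.

Step 3
Reactants: 4 (S)-1-[3-(benzyloxy)-4-methoxyphenyl]prop-2-en-1-ol; 5 propargyl bromide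
Product: 6 (S)-2-(benzyloxy)-1-methoxy-4-[1-(prop-2-yn-1-yloxy)prop-2-en-1-yl]benzene
Conditions: NaH, n-Bu4NI (cat.), THF, 0 °C to rt
Reagents that add atoms: propargyl bromide (5), C#CCBr
Why: Williamson ether synthesis (SN2 at a primary propargylic bromide) forms O1–C5 without touching the C–O bond at the stereocentre, so the S configuration is retained.

Step 4
Reactants: 7 5-bromo-2-methoxyphenol
Product: 8 2-(benzyloxy)-4-bromo-1-methoxybenzene
Conditions: BnBr, K2CO3, DMF, rt
Reagents that add atoms: benzyl bromide, BrCc1ccccc1
Why: Williamson O-benzylation of a phenol gives both aryl rings the same base-, borane- and oxidant-stable protecting group.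

Step 5
Reactants: 6 (S)-2-(benzyloxy)-1-methoxy-4-[1-(prop-2-yn-1-yloxy)prop-2-en-1-yl]benzene; 8 2-(benzyloxy)-4-bromo-1-methoxybenzene
Product: 9 (S)-1-(3-benzyloxy-4-methoxyphenyl)allyl 3-(3-benzyloxy-4-methoxyphenyl)prop-2-ynyl ether
Conditions: PdCl2(PhCN)2 (3 mol %), [HP(t-Bu)3]BF4 (6 mol %), CuI (2 mol %), i-Pr2NH, 1,4-dioxane, rt
Reagents that add atoms: none
Why: Sonogashira coupling; the bulky electron-rich phosphine should allow oxidative addition of the electron-rich aryl bromide at room temperature, and the alkyl allyl ether and its stereocentre are spectators under amine-buffered conditions.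

Step 6
Reactants: 9 (S)-1-(3-benzyloxy-4-methoxyphenyl)allyl 3-(3-benzyloxy-4-methoxyphenyl)prop-2-ynyl ether; 10 bis(pinacolato)diboron
Product: 11 (2S,3S,4Z)-2-(3-benzyloxy-4-methoxyphenyl)-4-(3-benzyloxy-4-methoxybenzylidene)-3-[(4,4,5,5-tetramethyl-1,3,2-dioxaborolan-2-yl)methyl]oxolane (2,3-trans)
Conditions: Pd(OAc)2 (5 mol %), B2pin2 (1.2 equiv), MeOH (1 equiv), toluene, 50 °C
Reagents that add atoms: bis(pinacolato)diboron (10), CC1(C)OB(OC1(C)C)B1OC(C)(C)C(C)(C)O1
Why: Pd(OAc)2 is reduced by the diboron and takes a proton from MeOH to give the active Pd–H, which adds syn across the alkyne of the coordinated enyne with hydrogen on the aryl-bearing C7 and palladium on C4, fixing the Z arylidene (aryl cis to C5). The vinylpalladium then inserts the vinyl group in a 5-exo-trig migratory insertion that makes C3–C4, closes the oxolane and leaves a primary CH2–Pd on the C3 arm. Transmetalation with B2pin2 and C–B reductive elimination release 11 and zerovalent palladium, which MeOH converts back to the hydride; this is the known Pd(OAc)2-catalysed borylative cyclisation of 1,6-enynes. The one new stereocentre, C3, is controlled by C2: in the envelope-like insertion transition state the C2 aryl group lies pseudo-equatorial and the alkene terminus turns away from it, which should give the 2,3-trans ring. The step needs regioselective hydropalladation, secured by the aryl/alkyl polarisation of the alkyne and by the fact that only palladium geminal to the C5 tether can reach the alkene. It also needs boron capture to outrun β-hydride loss from C3–H, which excess diboron, the phosphine-free catalyst and the mild temperature favour.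

Step 7
Reactants: 11 (2S,3S,4Z)-boronate
Product: 13 (S)-[3-(benzyloxy)-4-methoxyphenyl][(2S,3R,4R)-2-[3-(benzyloxy)-4-methoxyphenyl]-3-(hydroxymethyl)oxolan-4-yl]methanol (3,4-cis diol), via benzylic borane 12 (not isolated)
Conditions: BH3·THF, THF, 0 °C to rt; then aq NaOH, 30% H2O2, 0 °C to rt
Reagents that add atoms: borane–tetrahydrofuran, B.C1CCOC1; hydrogen peroxide, OO
Why: Hydroboration–oxidation; borane should add syn to the trisubstituted styrene-type alkene with boron on the less substituted benzylic C7 and hydrogen on C4 from the face opposite the C3 arm, the pinacol boronate rides along untouched at carbon, and alkaline peroxide converts both C–B bonds into C–OH with retention, so one operation unmasks the arm and oxygenates C7.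

Step 8
Reactants: 13 3,4-cis diol
Product: 14 (S)-[3-(benzyloxy)-4-methoxyphenyl][(2S,3R,4R)-2-[3-(benzyloxy)-4-methoxyphenyl]-3-{[(tert-butyldimethylsilyl)oxy]methyl}oxolan-4-yl]methanol
Conditions: TBSCl (1.05 equiv), imidazole, CH2Cl2, 0 °C
Reagents that add atoms: tert-butyldimethylsilyl chloride, CC(C)(C)[Si](C)(C)Cl
Why: Chemoselective silylation of a primary alcohol over a hindered secondary benzylic one keeps the arm out of the oxidation and stops it from trapping the 3,4-cis ketone as a bicyclic hemiketal during equilibration.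

Step 9
Reactants: 14 mono-TBS ether
Product: 16 [3-(benzyloxy)-4-methoxyphenyl][(2S,3R,4S)-2-[3-(benzyloxy)-4-methoxyphenyl]-3-{[(tert-butyldimethylsilyl)oxy]methyl}oxolan-4-yl]methanone (all-trans ketone), via 3,4-cis ketone 15 (not isolated)
Conditions: Dess–Martin periodinane, CH2Cl2, 0 °C to rt; aq NaHCO3/Na2S2O3 wash; crude 15, DBU (0.2 equiv), toluene, 60 °C
Reagents that add atoms: none
Why: Dess–Martin oxidation erases C7, and amidine-catalysed enolisation of the aryl ketone then equilibrates C4 to the more stable epimer in which aryl, arm and aroyl alternate faces (C4 = S); expulsion of O1 from the enolate is held back because the C5–O1 bond lies close to the nodal plane of the exocyclic enolate, and in an aprotic medium it could only re-close.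

Step 10
Reactants: 16 all-trans ketone
Product: 17 [3-(benzyloxy)-4-methoxyphenyl][(2S,3R,4S)-2-[3-(benzyloxy)-4-methoxyphenyl]-3-(hydroxymethyl)oxolan-4-yl]methanone
Conditions: n-Bu4NF, AcOH (1:1), THF, 0 °C to rt
Reagents that add atoms: none
Why: Fluoride-mediated silyl ether cleavage, buffered with acetic acid so that the β-alkoxy ketone meets no strong base; C4 already has its thermodynamic configuration, and the trans γ-hydroxy ketone cannot close to an unstrained hemiketal.

Step 11
Reactants: 17 dibenzyl ether of the target
Product: 18 (3-hydroxy-4-methoxyphenyl)[(2S,3R,4S)-2-(3-hydroxy-4-methoxyphenyl)-3-(hydroxymethyl)oxolan-4-yl]methanone (target, CNP0234761.1)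
Conditions: H2 (1 atm), Pd/C (10 wt %), EtOAc, rt, stopped once both benzyl groups are gone
Reagents that add atoms: none
Why: Catalytic hydrogenolysis; aryl benzyl ethers should cleave much faster than the electron-rich aryl ketone is reduced or the cyclic benzylic C2–O1 bond is broken in a neutral aprotic solvent at atmospheric pressure, and no stereocentre is involved.

**Compound list**
1 | 3-(benzyloxy)-4-methoxybenzaldehyde | COc1ccc(C=O)cc1OCc1ccccc1 | starting material
2 | vinylmagnesium bromide | C=C[Mg]Br | starting material
3 | rac-1-[3-(benzyloxy)-4-methoxyphenyl]prop-2-en-1-ol | C=CC(O)c1ccc(OC)c(OCc2ccccc2)c1 | intermediate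
4 | (S)-1-[3-(benzyloxy)-4-methoxyphenyl]prop-2-en-1-ol | C=C[C@H](O)c1ccc(OC)c(OCc2ccccc2)c1 | intermediate
5 | propargyl bromide | C#CCBr | starting material
6 | (S)-2-(benzyloxy)-1-methoxy-4-[1-(prop-2-yn-1-yloxy)prop-2-en-1-yl]benzene | C=C[C@H](OCC#C)c1ccc(OC)c(OCc2ccccc2)c1 | intermediate
7 | 5-bromo-2-methoxyphenol | COc1ccc(Br)cc1O | starting material
8 | 2-(benzyloxy)-4-bromo-1-methoxybenzene | COc1ccc(Br)cc1OCc1ccccc1 | intermediate
9 | (S)-1-(3-benzyloxy-4-methoxyphenyl)allyl 3-(3-benzyloxy-4-methoxyphenyl)prop-2-ynyl ether | C=C[C@H](OCC#Cc1ccc(OC)c(OCc2ccccc2)c1)c1ccc(OC)c(OCc2ccccc2)c1 | intermediate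
10 | bis(pinacolato)diboron | CC1(C)OB(OC1(C)C)B1OC(C)(C)C(C)(C)O1 | starting material
11 | (2S,3S,4Z)-2-aryl-4-arylidene-3-[(pinacolboryl)methyl]oxolane, aryl = 3-benzyloxy-4-methoxyphenyl, 2,3-trans | COc1ccc(/C=C2\CO[C@H](c3ccc(OC)c(OCc4ccccc4)c3)[C@H]2CB5OC(C)(C)C(C)(C)O5)cc1OCc1ccccc1 | intermediate
12 | (2S,3S,4R)-2-aryl-4-[(S)-aryl(boranyl)methyl]-3-[(pinacolboryl)methyl]oxolane, syn adduct, 3,4-cis | COc1ccc([C@@H](B)[C@H]2CO[C@H](c3ccc(OC)c(OCc4ccccc4)c3)[C@H]2CB5OC(C)(C)C(C)(C)O5)cc1OCc1ccccc1 | intermediate
13 | (S)-aryl[(2S,3R,4R)-2-aryl-3-(hydroxymethyl)oxolan-4-yl]methanol, 2,3-trans-3,4-cis diol | COc1ccc([C@@H](O)[C@H]2CO[C@H](c3ccc(OC)c(OCc4ccccc4)c3)[C@H]2CO)cc1OCc1ccccc1 | intermediate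
14 | primary TBS ether of 13 | COc1ccc([C@@H](O)[C@H]2CO[C@H](c3ccc(OC)c(OCc4ccccc4)c3)[C@H]2CO[Si](C)(C)C(C)(C)C)cc1OCc1ccccc1 | intermediate
15 | (2S,3R,4R) ketone, 3,4-cis, TBS ether | COc1ccc(C(=O)[C@H]2CO[C@H](c3ccc(OC)c(OCc4ccccc4)c3)[C@H]2CO[Si](C)(C)C(C)(C)C)cc1OCc1ccccc1 | intermediate
16 | (2S,3R,4S) ketone, all-trans, TBS ether | COc1ccc(C(=O)[C@@H]2CO[C@H](c3ccc(OC)c(OCc4ccccc4)c3)[C@H]2CO[Si](C)(C)C(C)(C)C)cc1OCc1ccccc1 | intermediate
17 | (2S,3R,4S) hydroxy ketone, dibenzyl ether of the target | COc1ccc(C(=O)[C@@H]2CO[C@H](c3ccc(OC)c(OCc4ccccc4)c3)[C@H]2CO)cc1OCc1ccccc1 | intermediate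
18 | (3-hydroxy-4-methoxyphenyl)[(2S,3R,4S)-2-(3-hydroxy-4-methoxyphenyl)-3-(hydroxymethyl)oxolan-4-yl]methanone | COc1ccc(C(=O)[C@@H]2CO[C@H](c3ccc(OC)c(O)c3)[C@H]2CO)cc1O | target

**Step count**
Total steps: 11. Longest linear sequence: 10 steps (1, 2, 3, 5, 6, 7, 8, 9, 10, 11); step 4 is the side branch.

**Steps most likely to fail**

Step 6.
- What may go wrong: β-hydride elimination from the primary alkylpalladium overtakes boron transfer. Zerovalent palladium may also ionise the doubly activated C2–O1 allylic ether and erode the C2 configuration, or facial discrimination at C3 may be weak.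
- Fallback: the same C3–C4 bond is closed by a radical instead of an organopalladium species.
- From 9, epoxidation of the vinyl group (mCPBA, NaHCO3, CH2Cl2, rt) gives the epoxy ether F1. Its oxirane carbon forms as a mixture, which is harmless because it becomes a radical centre.
- Cp2TiCl (trivalent titanium, made in the flask from Cp2TiCl2 and Zn dust in THF) opens the oxirane homolytically to the C3 radical carrying the CH2O–Ti arm.
- This radical adds 5-exo-dig to the aryl alkyne and, after acidic work-up, should give the homoallylic alcohol F2 (2,3-trans, alkene geometry immaterial).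
- Hydroboration–oxidation of F2 under the conditions of step 7 rejoins the route at 13.

Step 7.
- What may go wrong: regiocontrol is lost, because the para-methoxy donor stabilises positive charge at C7 and so draws boron toward C4. Addition to the hindered trisubstituted alkene may also be sluggish.
- Fallback: an ionic oxygenation that profits from the same polarisation.
- From 11, NaBO3·4H2O in THF/H2O gives the Z homoallylic alcohol F3, and TBSCl/imidazole gives the silyl ether F4.
- NBS in aqueous acetone at 0 °C gives the bromohydrin F5; water opens the bromonium ion at benzylic C7 and bromine stays on C4.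
- Radical debromination with (Me3Si)3SiH and AIBN in toluene at 80 °C delivers 14 together with its C4/C7 epimers. Step 9 funnels all of these into 16.

Step 11.
- What may go wrong: over-reduction, that is, hydrogenation of the aryl ketone or hydrogenolysis of the benzylic C2–O1 ring bond before both benzyl ethers are cleaved.
- Fallback: Lewis-acid cleavage replaces reductive cleavage.
- From 17, BCl3 with pentamethylbenzene as cation scavenger (CH2Cl2, −78 °C, MeOH quench) removes the aryl benzyl groups and gives 18 directly. The path holds no new compound (F0).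

**Further compounds**
F1 | step 6 | 2-{(R)-[3-(benzyloxy)-4-methoxyphenyl]({3-[3-(benzyloxy)-4-methoxyphenyl]prop-2-yn-1-yl}oxy)methyl}oxirane, oxirane carbon unassigned | C3OC3[C@H](OCC#Cc1ccc(OC)c(OCc2ccccc2)c1)c1ccc(OC)c(OCc2ccccc2)c1
F2 | step 6 | [(2S,3R)-2-(3-benzyloxy-4-methoxyphenyl)-4-(3-benzyloxy-4-methoxybenzylidene)oxolan-3-yl]methanol, alkene geometry unassigned | COc1ccc(C=C2CO[C@H](c3ccc(OC)c(OCc4ccccc4)c3)[C@H]2CO)cc1OCc1ccccc1
F3 | step 7 | [(2S,3R,4Z)-2-(3-benzyloxy-4-methoxyphenyl)-4-(3-benzyloxy-4-methoxybenzylidene)oxolan-3-yl]methanol | COc1ccc(/C=C2\CO[C@H](c3ccc(OC)c(OCc4ccccc4)c3)[C@H]2CO)cc1OCc1ccccc1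
F4 | step 7 | tert-butyldimethylsilyl ether of F3 | COc1ccc(/C=C2\CO[C@H](c3ccc(OC)c(OCc4ccccc4)c3)[C@H]2CO[Si](C)(C)C(C)(C)C)cc1OCc1ccccc1
F5 | step 7 | (2S,3R)-4-bromo-4-[aryl(hydroxy)methyl]-2-aryl-3-(silyloxymethyl)oxolane, aryl = 3-benzyloxy-4-methoxyphenyl, C4 and C7 unassigned | COc1ccc(C(O)C2(Br)CO[C@H](c3ccc(OC)c(OCc4ccccc4)c3)[C@H]2CO[Si](C)(C)C(C)(C)C)cc1OCc1ccccc1
F0 | step 11 | none | none
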